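**Retrosynthetic overview**
- The chalcone C=C comes from a Claisen–Schmidt condensation of a ring A methyl ketone with the ring B aldehyde. The acetyl carbon is brought in by ortho-formylation of the free phenol that the key step creates, and protecting groups come off last.
- The strategy rests on ring A (C1'–C6'): oxygen sits on the alternate carbons C2', C4' and C6', and C7 is attached at C3' between the C2' and C4' oxygens. This is the pattern a Danheiser benzannulation gives from a 3-alkoxycyclobutenone carrying C7 on its sp3 carbon and methoxyacetylene. The new ring bonds are alkyne CH to the ketene carbon and alkyne C(OMe) to cyclobutenone C2.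
- The cyclobutenone comes from a [2+2] cycloaddition of the ketene of a 3-aryl-alk-4-enoic acid with a 2-(trimethylsilyl)ethyl ynol ether.
- The acid comes from a Johnson–Claisen rearrangement (C5 to C7 chirality transfer, E C5=C6) of a (3S,5R,6E)-allylic alcohol. C5 is set by a catalysed alkenylzinc addition and C3 by a Brown allylation.
- Ring order: the three 4-oxyphenyl rings are bought; the four-membered ring (step 13) is made and then consumed in forming ring A (step 15), the only ring built.

Key step: step 15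

Remark 1: Ar = 4-(methoxymethoxy)phenyl, MOM = methoxymethyl, TBS = tert-butyldimethylsilyl. The chain is numbered as in the target (C1 the ArCH2 carbon, C3 the carbinol, C7 the diarylmethine); the target is (3S,7R). "Hp" is the group –C7H(Ar)–C6H=C5H–C4H2–C3H(OTBS)–C2H2–C1H2–Ar, bound through C7, (5E), (3S), with C7 arranged in space as in the target.

Remark 2 (assumption on the chemistry): both oxygens flanking C3' end as free hydroxyls, so the two ring CH positions of the benzannulation product lead to the same target. The acyl group is placed on the CH ortho to the free phenol, and ring A is numbered from that carbon (C1'). On this numbering the new bonds of step 15 are C1'–C2' and C5'–C6'; numbered the other way round, the same two bonds are C4'–C5' and C1'–C6'.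

**Step 1**
Reactants: 1 4-hydroxybenzaldehyde
Product: 2 4-(methoxymethoxy)benzaldehyde
Conditions: MOMCl, iPr2NEt, CH2Cl2, 0 °C → rt
Reagents that add atoms: chloromethyl methyl ether, COCCl
Why: O-alkylation of the phenol with the reactive α-chloro ether (Williamson-type) masks it as a base-stable acetal that is removed by acid at the end.

**Step 2**
Reactants: 2 4-(methoxymethoxy)benzaldehyde
Product: 3 1-ethynyl-4-(methoxymethoxy)benzene
Conditions: dimethyl (1-diazo-2-oxopropyl)phosphonate, K2CO3, MeOH, rt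
Reagents that add atoms: dimethyl (1-diazo-2-oxopropyl)phosphonate, COP(=O)(OC)C(=[N+]=[N-])C(C)=O
Why: Ohira–Bestmann homologation, in which the diazomethylphosphonate anion formed by methanolysis adds to the aldehyde and the resulting alkylidene carbene rearranges to the terminal alkyne under mildly basic conditions that the aryl MOM ether tolerates.

**Step 3**
Reactants: 4 methyl 3-(4-hydroxyphenyl)propanoate
Product: 5 methyl 3-[4-(methoxymethoxy)phenyl]propanoate
Conditions: MOMCl, iPr2NEt, CH2Cl2, 0 °C → rt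
Reagents that add atoms: chloromethyl methyl ether, COCCl
Why: The same phenol O-alkylation as in step 1.

**Step 4**
Reactants: 5 methyl 3-[4-(methoxymethoxy)phenyl]propanoate
Product: 6 3-[4-(methoxymethoxy)phenyl]propanal
Conditions: iBu2AlH (1.05 equiv), CH2Cl2, −78 °C; aq. sodium potassium tartrate
Reagents that add atoms: none
Why: Partial ester reduction, in which the tetrahedral aluminium hemiacetal is stable at −78 °C and releases the aldehyde only on work-up.

**Step 5**
Reactants: 6 3-[4-(methoxymethoxy)phenyl]propanal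
Product: 7 (3S)-1-[4-(methoxymethoxy)phenyl]hex-5-en-3-ol
Conditions: (+)-Ipc2B(allyl) (from (−)-α-pinene), Et2O, −78 °C; then NaOH, H2O2
Reagents that add atoms: (+)-B-allyldiisopinocampheylborane, C=CCB(C1CC2CC(C1C)C2(C)C)C1CC2CC(C1C)C2(C)C
Why: Brown allylation through a closed chair transition state, in which this antipode of the reagent delivers allyl to the Re face of the aldehyde and so should set C3 as S (reagent control).

**Step 6**
Reactants: 7 (3S)-1-[4-(methoxymethoxy)phenyl]hex-5-en-3-ol
Product: 8 (3S)-3-(tert-butyldimethylsilyloxy)-1-[4-(methoxymethoxy)phenyl]hex-5-ene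
Conditions: TBSCl, imidazole, DMF, rt
Reagents that add atoms: tert-butyldimethylsilyl chloride, CC(C)(C)[Si](C)(C)Cl
Why: Imidazole-promoted silylation of the secondary alcohol gives an ether that survives every step up to the fluoride treatment in step 20.

**Step 7**
Reactants: 8 (3S)-3-(tert-butyldimethylsilyloxy)-1-[4-(methoxymethoxy)phenyl]hex-5-ene
Product: 9 (3S)-3-(tert-butyldimethylsilyloxy)-5-[4-(methoxymethoxy)phenyl]pentanal
Conditions: O3, CH2Cl2, −78 °C (stopped at first excess); then PPh3, −78 °C → rt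
Reagents that add atoms: ozone, [O-][O+]=O
Why: Ozonolysis with reductive work-up, in which the terminal alkene reacts far faster than the alkoxyarenes and the C3 centre is untouched.

**Step 8**
Reactants: 3 1-ethynyl-4-(methoxymethoxy)benzene; 9 (3S)-3-(tert-butyldimethylsilyloxy)-5-[4-(methoxymethoxy)phenyl]pentanal
Product: 12 (3S,5R,6E)-3-(tert-butyldimethylsilyloxy)-1,7-bis[4-(methoxymethoxy)phenyl]hept-6-en-5-ol, via alkenylborane 10 (not isolated), via alkenylzinc 11 (not isolated)
Conditions: 3, Cy2BH (from BH3·SMe2 and cyclohexene), PhMe, 0 °C → rt; Et2Zn, −78 °C; (2S)-(−)-3-exo-morpholinoisoborneol (4 mol%), then 9, −20 → 0 °C; H2O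
Reagents that add atoms: none
Why: Syn-hydroboration gives the (E)-alkenylborane, boron-to-zinc exchange gives the alkenylzinc, and the amino-alcohol-catalysed 1,2-addition (Si-face attack under catalyst control) should set C5 as R, anti to the C3 silyl ether, with the minor diastereomer removed by chromatography.

**Step 9**
Reactants: 12 (3S,5R,6E)-3-(tert-butyldimethylsilyloxy)-1,7-bis[4-(methoxymethoxy)phenyl]hept-6-en-5-ol
Product: 15 ethyl (3R,4E,7S)-7-(tert-butyldimethylsilyloxy)-3,9-bis[4-(methoxymethoxy)phenyl]non-4-enoate, via mixed orthoester 13 (not isolated), via ketene acetal 14 (not isolated)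
Conditions: MeC(OEt)3 (8 equiv), EtCO2H (0.1 equiv), xylene, 135 °C, EtOH distilled off
Reagents that add atoms: triethyl orthoacetate, CCOC(C)(OCC)OCC
Why: Johnson–Claisen rearrangement, in which the chair transition state with the C4 chain equatorial forms the new C–C bond at C7 on the face from which the C5–O bond leaves, so C5 (R) is transferred to C7 (spatial arrangement of the target) and the new C5=C6 bond is E.

**Step 10**
Reactants: 15 ethyl (3R,4E,7S)-7-(tert-butyldimethylsilyloxy)-3,9-bis[4-(methoxymethoxy)phenyl]non-4-enoate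
Product: 16 (3R,4E,7S)-7-(tert-butyldimethylsilyloxy)-3,9-bis[4-(methoxymethoxy)phenyl]non-4-enoic acid
Conditions: LiOH, THF/MeOH/H2O, rt; then dilute HCl to pH 4, 0 °C
Reagents that add atoms: lithium hydroxide, [Li+].[OH-]
Why: Saponification of the ethyl ester, which cannot epimerise C7 because that centre is β to the carboxyl group.

**Step 11**
Reactants: 17 2-chloro-1,1-dimethoxyethane; 18 2-(trimethylsilyl)ethanol
Product: 19 2-chloro-1,1-bis[2-(trimethylsilyl)ethoxy]ethane
Conditions: 18 (2.3 equiv), p-toluenesulfonic acid (cat.), PhMe, 90 °C, MeOH distilled off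
Reagents that add atoms: none
Why: Acid-catalysed transacetalisation driven by removal of methanol, which avoids forming the base-labile alkoxide of a β-silyl alcohol.

**Step 12**
Reactants: 19 2-chloro-1,1-bis[2-(trimethylsilyl)ethoxy]ethane
Product: 21 [2-(ethynyloxy)ethyl]trimethylsilane, via sodium alkynyl ether 20 (not isolated)
Conditions: NaNH2 (3 equiv), liq. NH3, −33 °C; then H2O, −70 °C; pentane extraction, distillation
Reagents that add atoms: none
Why: The classical alkoxyacetylene synthesis, a double elimination (loss of alkoxide, then of HCl) from the α-chloro acetal, with the product held as its sodium acetylide until the quench.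

**Step 13**
Reactants: 16 (3R,4E,7S)-7-(tert-butyldimethylsilyloxy)-3,9-bis[4-(methoxymethoxy)phenyl]non-4-enoic acid; 21 [2-(ethynyloxy)ethyl]trimethylsilane
Product: 24 4-Hp-3-[2-(trimethylsilyl)ethoxy]cyclobut-2-en-1-one (C4 epimers), via acid chloride 22 (not isolated), via ketene 23 (not isolated)
Conditions: 1-chloro-N,N,2-trimethylprop-1-en-1-amine, CH2Cl2, 0 °C → rt; then added over 4 h to 21 (3 equiv), Et3N (1.5 equiv), MeCN, rt → 40 °C
Reagents that add atoms: none
Why: The α-chloroenamine forms the acid chloride under neutral conditions that spare the MOM and silyl ethers, Et3N dehydrochlorinates it to the aldoketene, and a regiospecific ketene–ynol ether [2+2] cycloaddition (nucleophilic CH carbon to the ketene carbonyl carbon, ynol ether in excess and slow addition to outrun ketene dimerisation) gives the cyclobutenone, whose uncontrolled C4 centre becomes sp2 in step 15.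

**Step 14**
Reactants: 17 2-chloro-1,1-dimethoxyethane
Product: 26 methoxyethyne (methoxyacetylene), via sodium methoxyethynide 25 (not isolated)
Conditions: NaNH2 (3 equiv), liq. NH3, −33 °C; then H2O, −70 °C; distilled cold (bp about 23 °C), used as a PhMe solution
Reagents that add atoms: none
Why: The same double elimination as in step 12, applied to the commercial acetal.

**Step 15**
Reactants: 24 4-Hp-3-[2-(trimethylsilyl)ethoxy]cyclobut-2-en-1-one; 26 methoxyethyne
Product: 31 2-Hp-5-methoxy-3-[2-(trimethylsilyl)ethoxy]phenol, via vinylketene 27 (not isolated), via vinylcyclobutenone 28 (not isolated), via dienylketene 29 (not isolated), via cyclohexadienone 30 (not isolated)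
Conditions: 26 (5 equiv), PhMe, 80 → 110 °C, sealed tube
Reagents that add atoms: none
Why: Danheiser benzannulation, the known reaction of cyclobutenones with alkoxyacetylenes: thermal conrotatory 4π opening of the cyclobutenone gives the vinylketene, the nucleophilic CH carbon of methoxyacetylene bonds to the ketene carbonyl carbon in a regiospecific [2+2] cycloaddition, and reversible 4π opening of the new cyclobutenone gives the dienylketene. Ring A closes by a disrotatory 6π electrocyclisation that joins the ketene carbon to the former cyclobutenone C4 (the C2'–C3' bond), and tautomerisation of the cyclohexadienone gives the phenol. The net new ring bonds are ketene carbon–CH (C2'–C1') and cyclobutenone C2–C(OMe) (C5'–C6'), so the ketene carbonyl becomes the free C2' hydroxyl, the alkyne supplies C1'–H and C6'–OMe, and the alkoxy-bearing carbon becomes C4'. No stereocentre is formed, both C4 epimers of the cyclobutenone converge, and C7 is never α to a carbonyl or part of a π system, so it should keep its configuration. The regiochemistry needed (OMe para to C3', free OH next to it) follows from the ketene and ynol ether polarity. Outward rotation of the C7 substituent in the first ring opening keeps the C7–H away from the ketene, so a 1,5-hydrogen shift should not compete.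

**Step 16**
Reactants: 31 2-Hp-5-methoxy-3-[2-(trimethylsilyl)ethoxy]phenol
Product: 32 2-hydroxy-3-Hp-6-methoxy-4-[2-(trimethylsilyl)ethoxy]benzaldehyde
Conditions: MgCl2 (2 equiv), Et3N (4 equiv), (CH2O)n (6 equiv), THF, 65 °C; dilute HCl work-up, 0 °C
Reagents that add atoms: paraformaldehyde (as formaldehyde), C=O
Why: Magnesium-mediated ortho-formylation, in which the magnesium phenoxide delivers formaldehyde to the only free ortho position (the future C1') and a second formaldehyde oxidises the benzylic alkoxide by hydride transfer, under conditions that leave the MOM, silyl and alkene groups alone.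

**Step 17**
Reactants: 32 2-hydroxy-3-Hp-6-methoxy-4-[2-(trimethylsilyl)ethoxy]benzaldehyde
Product: 33 1-{2-hydroxy-3-Hp-6-methoxy-4-[2-(trimethylsilyl)ethoxy]phenyl}ethanol (carbinol epimers)
Conditions: MeMgBr (3 equiv), THF, −40 → 0 °C; H2O
Reagents that add atoms: methylmagnesium bromide, C[Mg]Br
Why: Grignard 1,2-addition after deprotonation of the phenol by the first equivalent; the new carbinol centre is not controlled because it is oxidised away in step 18.

**Step 18**
Reactants: 33 1-{2-hydroxy-3-Hp-6-methoxy-4-[2-(trimethylsilyl)ethoxy]phenyl}ethanol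
Product: 34 1-{2-hydroxy-3-Hp-6-methoxy-4-[2-(trimethylsilyl)ethoxy]phenyl}ethanone
Conditions: MnO2 (activated, 20 equiv), CH2Cl2, rt
Reagents that add atoms: none
Why: Neutral oxidation of the benzylic alcohol by MnO2 gives the hydrogen-bonded ortho-hydroxyacetophenone without acid that could ionise the ortho-hydroxybenzylic carbinol.

**Step 19**
Reactants: 34 1-{2-hydroxy-3-Hp-6-methoxy-4-[2-(trimethylsilyl)ethoxy]phenyl}ethanone; 2 4-(methoxymethoxy)benzaldehyde
Product: 36 (E)-1-{2-hydroxy-3-Hp-6-methoxy-4-[2-(trimethylsilyl)ethoxy]phenyl}-3-[4-(methoxymethoxy)phenyl]prop-2-en-1-one, via aldol adduct 35 (not isolated)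
Conditions: 2 (1.5 equiv), KOH (50% aq., 10 equiv), EtOH, rt; then dilute HCl to pH 5
Reagents that add atoms: none
Why: Claisen–Schmidt condensation, in which the methyl ketone enolate adds to the non-enolisable aldehyde and E1cB dehydration gives the (E)-enone, with the 4'-oxygen protected and the 2'-hydroxyl free.

**Step 20**
Reactants: 36 (E)-1-{2-hydroxy-3-Hp-6-methoxy-4-[2-(trimethylsilyl)ethoxy]phenyl}-3-[4-(methoxymethoxy)phenyl]prop-2-en-1-one
Product: 37 (E)-1-{2,4-dihydroxy-3-[(3S,5E)-3-hydroxy-1,7-bis(4-(methoxymethoxy)phenyl)hept-5-en-7-yl]-6-methoxyphenyl}-3-[4-(methoxymethoxy)phenyl]prop-2-en-1-one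
Conditions: Bu4NF (6 equiv), THF, 0 °C → rt (40 °C if needed); H2O
Reagents that add atoms: none
Why: Fluoride cleaves the C3 silyl ether and triggers β-elimination of the 2-(trimethylsilyl)ethyl ether (ethene and Me3SiF leave), the 4'-phenoxide para to the ketone being a good leaving group.

**Step 21**
Reactants: 37 (E)-1-{2,4-dihydroxy-3-[(3S,5E)-3-hydroxy-1,7-bis(4-(methoxymethoxy)phenyl)hept-5-en-7-yl]-6-methoxyphenyl}-3-[4-(methoxymethoxy)phenyl]prop-2-en-1-one
Product: 38 epicalyxin B
Conditions: HCl (3 M aq.), MeOH, rt → 40 °C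
Reagents that add atoms: none
Why: Acid-catalysed acetal exchange with methanol removes the three MOM groups as dimethoxymethane, and the mild temperature is chosen to avoid chalcone-to-flavanone cyclisation and ionisation at C7.

**Compound list**
1 | 4-hydroxybenzaldehyde | O=Cc1ccc(O)cc1 | starting material
2 | 4-(methoxymethoxy)benzaldehyde | COCOc1ccc(C=O)cc1 | intermediate
3 | 1-ethynyl-4-(methoxymethoxy)benzene | C#Cc1ccc(OCOC)cc1 | intermediate
4 | methyl 3-(4-hydroxyphenyl)propanoate | COC(=O)CCc1ccc(O)cc1 | starting material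
5 | methyl 3-[4-(methoxymethoxy)phenyl]propanoate | COCOc1ccc(CCC(=O)OC)cc1 | intermediate
6 | 3-[4-(methoxymethoxy)phenyl]propanal | COCOc1ccc(CCC=O)cc1 | intermediate
7 | (3S)-1-[4-(methoxymethoxy)phenyl]hex-5-en-3-ol | C=CC[C@@H](O)CCc1ccc(OCOC)cc1 | intermediate
8 | (3S)-3-(tert-butyldimethylsilyloxy)-1-[4-(methoxymethoxy)phenyl]hex-5-ene | C=CC[C@@H](O[Si](C)(C)C(C)(C)C)CCc1ccc(OCOC)cc1 | intermediate
9 | (3S)-3-(tert-butyldimethylsilyloxy)-5-[4-(methoxymethoxy)phenyl]pentanal | O=CC[C@@H](O[Si](C)(C)C(C)(C)C)CCc1ccc(OCOC)cc1 | intermediate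
10 | (E)-dicyclohexyl{2-[4-(methoxymethoxy)phenyl]ethenyl}borane | COCOc1ccc(/C=C/B(C2CCCCC2)C2CCCCC2)cc1 | intermediate
11 | ethyl{(E)-2-[4-(methoxymethoxy)phenyl]ethenyl}zinc | CC[Zn]/C=C/c1ccc(OCOC)cc1 | intermediate
12 | (3S,5R,6E)-3-(tert-butyldimethylsilyloxy)-1,7-bis[4-(methoxymethoxy)phenyl]hept-6-en-5-ol | COCOc1ccc(/C=C/[C@H](O)C[C@@H](O[Si](C)(C)C(C)(C)C)CCc2ccc(OCOC)cc2)cc1 | intermediate
13 | mixed orthoester of 12 (1,1-diethoxyethyl ether at O5) | CCOC(C)(OCC)O[C@@H](/C=C/c1ccc(OCOC)cc1)C[C@@H](O[Si](C)(C)C(C)(C)C)CCc1ccc(OCOC)cc1 | intermediate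
14 | ketene acetal of 12 (1-ethoxyethenyl ether at O5) | C=C(OCC)O[C@@H](/C=C/c1ccc(OCOC)cc1)C[C@@H](O[Si](C)(C)C(C)(C)C)CCc1ccc(OCOC)cc1 | intermediate
15 | ethyl (3R,4E,7S)-7-(tert-butyldimethylsilyloxy)-3,9-bis[4-(methoxymethoxy)phenyl]non-4-enoate | CCOC(=O)C[C@H](/C=C/C[C@@H](O[Si](C)(C)C(C)(C)C)CCc1ccc(OCOC)cc1)c1ccc(OCOC)cc1 | intermediate
16 | (3R,4E,7S)-7-(tert-butyldimethylsilyloxy)-3,9-bis[4-(methoxymethoxy)phenyl]non-4-enoic acid | OC(=O)C[C@H](/C=C/C[C@@H](O[Si](C)(C)C(C)(C)C)CCc1ccc(OCOC)cc1)c1ccc(OCOC)cc1 | intermediate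
17 | 2-chloro-1,1-dimethoxyethane (chloroacetaldehyde dimethyl acetal) | COC(CCl)OC | starting material
18 | 2-(trimethylsilyl)ethanol | C[Si](C)(C)CCO | starting material
19 | 2-chloro-1,1-bis[2-(trimethylsilyl)ethoxy]ethane | ClCC(OCC[Si](C)(C)C)OCC[Si](C)(C)C | intermediate
20 | sodium 2-[2-(trimethylsilyl)ethoxy]ethynide | [Na]C#COCC[Si](C)(C)C | intermediate
21 | [2-(ethynyloxy)ethyl]trimethylsilane | C#COCC[Si](C)(C)C | intermediate
22 | acid chloride of 16 | ClC(=O)C[C@H](/C=C/C[C@@H](O[Si](C)(C)C(C)(C)C)CCc1ccc(OCOC)cc1)c1ccc(OCOC)cc1 | intermediate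
23 | ketene Hp–CH=C=O | O=C=C[C@H](/C=C/C[C@@H](O[Si](C)(C)C(C)(C)C)CCc1ccc(OCOC)cc1)c1ccc(OCOC)cc1 | intermediate
24 | 4-Hp-3-[2-(trimethylsilyl)ethoxy]cyclobut-2-en-1-one (C4 epimers) | O=C1C=C(OCC[Si](C)(C)C)C1[C@H](/C=C/C[C@@H](O[Si](C)(C)C(C)(C)C)CCc1ccc(OCOC)cc1)c1ccc(OCOC)cc1 | intermediate
25 | sodium methoxyethynide | [Na]C#COC | intermediate
26 | methoxyethyne (methoxyacetylene) | COC#C | intermediate
27 | vinylketene O=C=CH–C(OCH2CH2SiMe3)=CH–Hp | O=C=C/C(OCC[Si](C)(C)C)=C/[C@H](/C=C/C[C@@H](O[Si](C)(C)C(C)(C)C)CCc1ccc(OCOC)cc1)c1ccc(OCOC)cc1 | intermediate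
28 | 3-methoxy-4-{2-Hp-1-[2-(trimethylsilyl)ethoxy]ethenyl}cyclobut-2-en-1-one | COC1=CC(=O)C1/C(OCC[Si](C)(C)C)=C/[C@H](/C=C/C[C@@H](O[Si](C)(C)C(C)(C)C)CCc1ccc(OCOC)cc1)c1ccc(OCOC)cc1 | intermediate
29 | dienylketene O=C=CH–C(OMe)=CH–C(OCH2CH2SiMe3)=CH–Hp | O=C=C/C(OC)=C\C(OCC[Si](C)(C)C)=C\[C@H](/C=C/C[C@@H](O[Si](C)(C)C(C)(C)C)CCc1ccc(OCOC)cc1)c1ccc(OCOC)cc1 | intermediate
30 | 6-Hp-3-methoxy-5-[2-(trimethylsilyl)ethoxy]cyclohexa-2,4-dien-1-one | COC1=CC(=O)C([C@H](/C=C/C[C@@H](O[Si](C)(C)C(C)(C)C)CCc2ccc(OCOC)cc2)c2ccc(OCOC)cc2)C(OCC[Si](C)(C)C)=C1 | intermediate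
31 | 2-Hp-5-methoxy-3-[2-(trimethylsilyl)ethoxy]phenol | COc1cc(O)c([C@H](/C=C/C[C@@H](O[Si](C)(C)C(C)(C)C)CCc2ccc(OCOC)cc2)c2ccc(OCOC)cc2)c(OCC[Si](C)(C)C)c1 | intermediate
32 | 2-hydroxy-3-Hp-6-methoxy-4-[2-(trimethylsilyl)ethoxy]benzaldehyde | COc1cc(OCC[Si](C)(C)C)c([C@H](/C=C/C[C@@H](O[Si](C)(C)C(C)(C)C)CCc2ccc(OCOC)cc2)c2ccc(OCOC)cc2)c(O)c1C=O | intermediate
33 | 1-{2-hydroxy-3-Hp-6-methoxy-4-[2-(trimethylsilyl)ethoxy]phenyl}ethanol (carbinol epimers) | COc1cc(OCC[Si](C)(C)C)c([C@H](/C=C/C[C@@H](O[Si](C)(C)C(C)(C)C)CCc2ccc(OCOC)cc2)c2ccc(OCOC)cc2)c(O)c1C(C)O | intermediate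
34 | 1-{2-hydroxy-3-Hp-6-methoxy-4-[2-(trimethylsilyl)ethoxy]phenyl}ethanone | COc1cc(OCC[Si](C)(C)C)c([C@H](/C=C/C[C@@H](O[Si](C)(C)C(C)(C)C)CCc2ccc(OCOC)cc2)c2ccc(OCOC)cc2)c(O)c1C(C)=O | intermediate
35 | aldol adduct of 34 and 2 (β-hydroxy ketone, carbinol epimers) | COc1cc(OCC[Si](C)(C)C)c([C@H](/C=C/C[C@@H](O[Si](C)(C)C(C)(C)C)CCc2ccc(OCOC)cc2)c2ccc(OCOC)cc2)c(O)c1C(=O)CC(O)c1ccc(OCOC)cc1 | intermediate
36 | (E)-1-{2-hydroxy-3-Hp-6-methoxy-4-[2-(trimethylsilyl)ethoxy]phenyl}-3-[4-(methoxymethoxy)phenyl]prop-2-en-1-one | COc1cc(OCC[Si](C)(C)C)c([C@H](/C=C/C[C@@H](O[Si](C)(C)C(C)(C)C)CCc2ccc(OCOC)cc2)c2ccc(OCOC)cc2)c(O)c1C(=O)/C=C/c1ccc(OCOC)cc1 | intermediate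
37 | tris-MOM ether of epicalyxin B (2',4'- and C3-hydroxyls free) | COc1cc(O)c([C@H](/C=C/C[C@@H](O)CCc2ccc(OCOC)cc2)c2ccc(OCOC)cc2)c(O)c1C(=O)/C=C/c1ccc(OCOC)cc1 | intermediate
38 | epicalyxin B | COc1cc(O)c([C@H](/C=C/C[C@@H](O)CCc2ccc(O)cc2)c2ccc(O)cc2)c(O)c1C(=O)/C=C/c1ccc(O)cc1 | target

**Step count and risks**
Total: 21 steps. Longest linear sequence: 16 steps (4 → 5 → 6 → 7 → 8 → 9 → 12 → 15 → 16 → 24 → 31 → 32 → 33 → 34 → 36 → 37 → 38).

Step 15 (key step). The alkoxy-substituted vinylketene may dimerise or O-acylate the product phenol faster than the volatile, polymerisation-prone ynol ether intercepts it, or the cascade may stall before the 6π closure. The fallback sets out from 12 and returns to the route at 32; it also replaces steps 11 to 14, so it covers a poor ketene cycloaddition in step 13 as well. Ring A is bought, and C7 is created by a copper-mediated anti-SN2′ arylation with 1,3-chirality transfer. Mitsunobu esterification of 12 with picolinic acid (PPh3, diisopropyl azodicarboxylate, THF, 0 °C) should give the C5-inverted picolinate F1. Commercial 5-methoxybenzene-1,3-diol with 3,4-dihydro-2H-pyran and pyridinium p-toluenesulfonate (CH2Cl2) gives the bis(tetrahydropyranyl) ether F2. F2 is lithiated between the two acetal oxygens (n-BuLi, THF, 0 °C), transmetalated (MgBr2·OEt2, then CuBr·SMe2) and combined with F1 at −40 °C. The aryl group should enter C7 anti to the leaving picolinate while the double bond moves to C5=C6 (E), giving the coupled product F3 with the C7 configuration of the main route. Pyridinium p-toluenesulfonate in MeOH at rt should remove both tetrahydropyranyl groups and keep the aryl MOM ethers and the silyl ether, giving the symmetric resorcinol F4. Magnesium-mediated ortho-formylation (MgCl2, Et3N, paraformaldehyde, THF, 65 °C), for which both free ortho positions are equivalent, gives the aldehyde F5. Mitsunobu etherification of its non-chelated hydroxyl with 2-(trimethylsilyl)ethanol 18 gives 32.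

Step 9. Acid-promoted ionisation of the electron-rich cinnamyl-type alcohol (loss of configuration at C5, 1,3-transposition) may compete with orthoester exchange and erode the configuration transferred to C7. The fallback sets out from 12 and returns at 16, so it also replaces step 10. Acetylation (Ac2O, pyridine, 4-dimethylaminopyridine, CH2Cl2) gives the acetate F6. Ireland–Claisen rearrangement under purely basic conditions (LiN(SiMe3)2, Me3SiCl/Et3N, THF, −78 °C → 60 °C, then aqueous work-up) passes through the same chair arrangement and should deliver acid 16 directly.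

Step 8. Facial selectivity in the catalyst-controlled addition to an unbranched β-silyloxy aldehyde may be poor, and ethyl transfer from zinc may compete. The fallback sets out from 9 and 3 and returns at 12. The lithium acetylide of 3 (n-BuLi, THF, −78 °C) adds to 9 to give the propargylic alcohols F7 as a C5 mixture. MnO2 in CH2Cl2 oxidises them to the ynone F8. Noyori asymmetric transfer hydrogenation (RuCl[(R,R)-TsDPEN](p-cymene), iPrOH, rt) should give the (5R)-propargylic alcohol F9 under catalyst control. Trans-selective hydroalumination with NaAlH2(OCH2CH2OMe)2 (THF, 0 °C) gives the (E)-allylic alcohol 12.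

**Further compounds**
F1 | step 15 | (3S,5S,6E)-3-(tert-butyldimethylsilyloxy)-1,7-bis[4-(methoxymethoxy)phenyl]hept-6-en-5-yl pyridine-2-carboxylate | COCOc1ccc(/C=C/[C@@H](OC(=O)c2ccccn2)C[C@@H](O[Si](C)(C)C(C)(C)C)CCc2ccc(OCOC)cc2)cc1
F2 | step 15 | 1-methoxy-3,5-bis(tetrahydro-2H-pyran-2-yloxy)benzene | COc1cc(OC2CCCCO2)cc(OC2CCCCO2)c1
F3 | step 15 | 2-Hp-5-methoxy-1,3-bis(tetrahydro-2H-pyran-2-yloxy)benzene | COc1cc(OC2CCCCO2)c([C@H](/C=C/C[C@@H](O[Si](C)(C)C(C)(C)C)CCc2ccc(OCOC)cc2)c2ccc(OCOC)cc2)c(OC2CCCCO2)c1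
F4 | step 15 | 2-Hp-5-methoxybenzene-1,3-diol | COc1cc(O)c([C@H](/C=C/C[C@@H](O[Si](C)(C)C(C)(C)C)CCc2ccc(OCOC)cc2)c2ccc(OCOC)cc2)c(O)c1
F5 | step 15 | 2,4-dihydroxy-3-Hp-6-methoxybenzaldehyde | COc1cc(O)c([C@H](/C=C/C[C@@H](O[Si](C)(C)C(C)(C)C)CCc2ccc(OCOC)cc2)c2ccc(OCOC)cc2)c(O)c1C=O
F6 | step 9 | (3S,5R,6E)-3-(tert-butyldimethylsilyloxy)-1,7-bis[4-(methoxymethoxy)phenyl]hept-6-en-5-yl acetate | COCOc1ccc(/C=C/[C@H](OC(C)=O)C[C@@H](O[Si](C)(C)C(C)(C)C)CCc2ccc(OCOC)cc2)cc1
F7 | step 8 | (3S)-3-(tert-butyldimethylsilyloxy)-1,7-bis[4-(methoxymethoxy)phenyl]hept-6-yn-5-ol (C5 epimers) | COCOc1ccc(C#CC(O)C[C@@H](O[Si](C)(C)C(C)(C)C)CCc2ccc(OCOC)cc2)cc1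
F8 | step 8 | (3S)-3-(tert-butyldimethylsilyloxy)-1,7-bis[4-(methoxymethoxy)phenyl]hept-6-yn-5-one | COCOc1ccc(C#CC(=O)C[C@@H](O[Si](C)(C)C(C)(C)C)CCc2ccc(OCOC)cc2)cc1
F9 | step 8 | (3S,5R)-3-(tert-butyldimethylsilyloxy)-1,7-bis[4-(methoxymethoxy)phenyl]hept-6-yn-5-ol | COCOc1ccc(C#C[C@H](O)C[C@@H](O[Si](C)(C)C(C)(C)C)CCc2ccc(OCOC)cc2)cc1
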